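Cuts, in retrosynthetic order: C3=C4 (diene–ene ring-closing metathesis, with C16 supplied by ethylene through ene–yne metathesis of a C4≡C5 alkyne), C8–C17 (tethered Reformatsky lactone closure), C6–Cl (invertive opening of a C6–C7 epoxide), C7–C8 and C2–C3 (two Nozaki–Hiyama–Kishi couplings), C10–C11 (key step), C9–C10 (aldol), C1–C2 (conjugate addition).
Enabling feature: in ring A (C1–C14–C13–C12–C11–C10) the tertiary carbinol C11(OH)(CH3) stands next to the C12 carbonyl. This α-ketol maps back onto a 1-acetylcyclopentanol in which C12 is the carbinol carbon, C11 the acetyl carbonyl carbon and C10 the migrating ring carbon.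
Ring order in the forward direction: purchased cyclopentene ring, then ring A by one-carbon expansion, then the γ-lactone (C7, C8, C17, C19, O), then the ten-membered ring (C1 to C10) last.
Stereochemistry, part 1: C1 comes from a chiral copper catalyst; C10 and C9 from a bulky 1-silylvinyl group on C1 together with a syn-selective titanium aldol; transient C12 from osmylation anti to C9; C11 from the chelate of the key step; C2 from Felkin–Anh addition.
Stereochemistry, part 2: C6 and C7 come from a catalyst-controlled epoxidation followed by SN2 opening; C8 and C17 from the C7-tethered lactone closure; the Z C3=C4 alkene from the constraint of the ten-membered ring.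

Key step: step 7

Remark: C1 is the quaternary ring-fusion carbon; C2 to C9 run round the large ring to C10; C11 to C14 complete ring A; C16 is the exocyclic methylene carbon; C17 and C19 complete the lactone. 2-[(tert-Butyldiphenylsilyl)oxy]acetaldehyde and 3-(trimethylsilyl)propynal are taken as commercially available.

Step 1
Reactants: 1 3-methylcyclopent-2-en-1-one; 2 ethynyltrimethylsilane
Product: 5 trimethylsilyl enol ether (C10=C12) of (S)-3-methyl-3-[1-(trimethylsilyl)vinyl]cyclopentanone, via silylvinylalane 3 (not isolated), via aluminium enolate 4 (not isolated)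
Conditions: 2, DIBAL-H, hexane–THF, 55 °C; then 1, Cu(OTf)2 (5 mol %), chiral sulfonate-bearing imidazolinium salt (5 mol %), THF, −15 °C; then TMSOTf, −78 °C
Reagents that add atoms: trimethylsilyl triflate C[Si](C)(C)OS(=O)(=O)C(F)(F)F
Why: Hydroalumination puts aluminium on the silicon-bearing alkyne carbon, the copper–NHC-catalysed asymmetric conjugate addition of this alkenylalane to the β-methyl enone creates the quaternary C1 under ligand control (antipode chosen for 1S), and O-silylation stores the regiodefined C10=C12 enolate; the 1-silylvinyl group is preferred to plain vinyl because it has to outweigh the C1 methyl group sterically in step 2.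

Step 2
Reactants: 5 silyl enol ether; 6 2-[(tert-butyldiphenylsilyl)oxy]acetaldehyde
Product: 9 syn-aldol ketone (C10 bears CH(OH)CH2OTBDPS trans to the silylvinyl group; C1 C9 C10 configured as in 45), via lithium enolate 7 (not isolated), via titanium enolate 8 (not isolated)
Conditions: MeLi, THF, 0 °C; ClTi(OiPr)3, −78 °C; 6, −78 °C; aq. NH4Cl
Reagents that add atoms: none
Why: Enol silane cleavage and transmetalation give a triisopropoxytitanium enolate, a class whose aldol additions are syn-selective even for ring enolates, which sets C9, while the aldehyde reaches C10 on the face away from the bulky silylvinyl group, which sets the trans relation of C2 and C9.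

Step 3
Reactants: 9 syn-aldol ketone
Product: 10 C9 triisopropylsilyl ether of 9
Conditions: TIPSOTf, 2,6-lutidine, CH2Cl2, −78 to 0 °C
Reagents that add atoms: triisopropylsilyl triflate CC(C)[Si](OS(=O)(=O)C(F)(F)F)(C(C)C)C(C)C
Why: Silyl triflate with a hindered pyridine base protects the aldol hydroxyl without retro-aldol cleavage or β-elimination, and TIPS is chosen because it must survive the acid of step 8.

Step 4
Reactants: 10 protected ketone; 11 ethyltriphenylphosphonium bromide
Product: 13 (Z)-C12-ethylidenecyclopentane, via ethylidene ylide 12 (not isolated)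
Conditions: 11, KOtBu, THF, rt; then 10, rt to 50 °C
Reagents that add atoms: none
Why: Wittig ethylidenation of a hindered cyclopentanone, as practised on 17-oxo steroids, should outrun enolisation with the potassium-derived ylide, and the alkene geometry (Z expected) does not matter because C11 ends as a carbonyl carbon.

Step 5
Reactants: 13 ethylidenecyclopentane
Product: 14 C11,C12-diol (C12 hydroxyl trans to the C9 chain)
Conditions: OsO4 (5 mol %), NMO, acetone–H2O, rt
Reagents that add atoms: N-methylmorpholine N-oxide C[N+]1([O-])CCOCC1; water O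
Why: Upjohn dihydroxylation attacks the electron-rich trisubstituted alkene in preference to the hindered 1-silylvinyl group and approaches the face opposite the C9 side chain on the neighbouring carbon, so that the C12 hydroxyl ends trans to C9 (12R).

Step 6
Reactants: 14 diol
Product: 15 1-acetylcyclopentanol (1S,9S,10S,12R; acetyl cis to the C1 methyl group and to the C9 chain)
Conditions: IBX, DMSO, rt
Reagents that add atoms: none
Why: IBX oxidises the secondary alcohol of a vicinal diol to the α-ketol without glycol cleavage and cannot touch the tertiary C12 hydroxyl.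

Step 7
Reactants: 15 1-acetylcyclopentanol
Product: 17 2-hydroxy-2-methylcyclohexanone (ring A; 1S,9S,10S,11S), via dichloroaluminium chelate 16 (not isolated)
Conditions: MeAlCl2 (1.1 equiv), CH2Cl2, −78 to 0 °C; aq. Rochelle salt
Reagents that add atoms: none
Why: MeAlCl2 metalates the C12 hydroxyl with loss of methane and the dichloroaluminium centre also binds the acetyl oxygen, so that both oxygens are held syn in a five-membered chelate and C11 is activated; the C10–C12 σ bond, which overlaps with the π* orbital of the bound carbonyl, then migrates across the same face from C12 to C11, C10 keeping its configuration, and the former carbinol carbon C12 collapses to the ring ketone. This is an acyloin (α-ketol) rearrangement, closest in kind to the ring D enlargement of 17-hydroxypregnan-20-ones and to the conversion of 1-acylcyclopentanols into 2-hydroxycyclohexanones. Ring A is not closed by a cyclisation but grows out of the cyclopentane by insertion of C11 into the C10–C12 bond (one-carbon ring expansion), favoured by the unstrained cyclohexanone and its own aluminium chelate. The only new stereocentre, C11, is fixed by the chelate: with the acetyl group on the face of the C1 methyl group and its oxygen syn to the alkoxide, C10 can reach only one carbonyl face, which puts the C11 hydroxyl trans and the C11 methyl group cis to the C9 chain (11S). The step needs migration of C10 rather than C13; the secondary carbon C10 is the better migrating group, and the acetyl methyl group, which lies under the ring in the chelate, twists away from the C1 methyl group and the C9 chain toward C13, a twist that brings C10–C12 into and C13–C12 out of alignment with the carbonyl π system. Stoichiometric aluminium and low temperature hold the product as its chelate, so that reversal or a later methyl shift should not erode the kinetic outcome.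

Step 8
Reactants: 17 silylvinyl ketol
Product: 18 C1-vinyl ketol
Conditions: TFA (5 equiv), CH2Cl2, 0 °C to rt
Reagents that add atoms: none
Why: Acid protodesilylation of the vinylsilane (ipso protonation and loss of the silyl group from the β-silyl cation) uncovers the plain vinyl group once its steric task is done, the TIPS and TBDPS ethers resist anhydrous acid and no stereocentre of 17 is enolisable.

Step 9
Reactants: 18 vinyl ketol
Product: 19 C13=C14 cyclohexenone
Conditions: IBX·4-methoxypyridine N-oxide, DMSO, rt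
Reagents that add atoms: none
Why: IBX dehydrogenation of a ketone proceeds through its enol, and since C11 is fully substituted only the C13 methylene can enolise, so the C13=C14 enone is the single possible product.

Step 10
Reactants: 19 vinyl enone
Product: 20 C2 aldehyde
Conditions: O3, CH2Cl2, −78 °C (Sudan Red 7B end point); Me2S
Reagents that add atoms: ozone [O-][O+]=O
Why: Ozonolysis with an indicator end point cleaves the isolated monosubstituted alkene faster than the electron-poor enone and gives the neopentyl C2 aldehyde.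

Step 11
Reactants: 20 C2 aldehyde; 21 vinyl bromide
Product: 23 (2S)-allylic alcohol C2(OH)–CH=CH2, via vinylchromium dichloride 22 (not isolated)
Conditions: CrCl2 (4 equiv), NiCl2 (1 mol %), DMF, rt
Reagents that add atoms: none
Why: The Nozaki–Hiyama–Kishi reaction adds the vinylchromium reagent to the aldehyde only (enone and free tertiary alcohol are tolerated), and Felkin–Anh attack with C10 as the large group and the nucleophile passing the C1 methyl group gives the 2S carbinol.

Step 12
Reactants: 23 allylic alcohol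
Product: 24 C2,C11-bis(tert-butyldimethylsilyl) ether
Conditions: TBSOTf (3 equiv), 2,6-lutidine, CH2Cl2, 0 °C to rt
Reagents that add atoms: tert-butyldimethylsilyl triflate CC(C)(C)[Si](C)(C)OS(=O)(=O)C(F)(F)F
Why: Excess silyl triflate caps the C2 and the tertiary C11 hydroxyls in one operation, the enone having no enolisable hydrogen that could be silylated.

Step 13
Reactants: 24 tetrasilyl ether
Product: 25 C8 primary alcohol
Conditions: TBAF–AcOH (1:1), DMF, rt
Reagents that add atoms: none
Why: Acetic acid-buffered fluoride cleaves the unhindered primary TBDPS ether faster than the crowded secondary and tertiary alkylsilyl ethers and is too weakly basic to harm the enone.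

Step 14
Reactants: 25 primary alcohol
Product: 26 C8 aldehyde
Conditions: Dess–Martin periodinane, CH2Cl2, 0 °C to rt
Reagents that add atoms: none
Why: Dess–Martin oxidation delivers the α-silyloxy aldehyde under near-neutral conditions, so C9 is not epimerised.

Step 15
Reactants: 27 3-(trimethylsilyl)prop-2-ynal; 28 iodoform
Product: 30 (E)-(4-iodobut-3-en-1-yn-1-yl)trimethylsilane, via dichromium carbenoid 29 (not isolated)
Conditions: CrCl2 (6 equiv), THF, 0 °C
Reagents that add atoms: none
Why: Takai olefination converts the ynal into the E-vinyl iodide through a geminal dichromium reagent.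

Step 16
Reactants: 26 C8 aldehyde; 30 iodoenyne
Product: 32 (E)-enynol C8(OH)–C7H=C6H–C5≡C4–SiMe3, via alkenylchromium dichloride 31 (not isolated)
Conditions: CrCl2 (4 equiv), NiCl2 (1 mol %), DMSO–THF, rt
Reagents that add atoms: none
Why: A second Nozaki–Hiyama–Kishi coupling forms C7–C8 with retention of the E alkene geometry and complete preference for the aldehyde; the new C8 carbinol (Felkin–Anh epimer drawn) needs no control because step 18 removes it.

Step 17
Reactants: 32 silylated enynol
Product: 33 terminal enynol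
Conditions: K2CO3 (cat.), MeOH, 0 °C
Reagents that add atoms: none
Why: Carbonate-catalysed methanolysis cleaves only the alkynyl C–Si bond, all O-silyl groups here being far more hindered.

Step 18
Reactants: 33 terminal enynol
Product: 34 (E)-enynone (C8 ketone)
Conditions: Dess–Martin periodinane, CH2Cl2, 0 °C
Reagents that add atoms: none
Why: Dess–Martin oxidation of the allylic alcohol gives the E-enynone and merges both C8 epimers.

Step 19
Reactants: 34 enynone
Product: 35 trans-(6R,7S)-epoxy ketone
Conditions: La(OiPr)3 (10 mol %), (R)-BINOL (10 mol %), Ph3As=O (10 mol %), TBHP (decane), 4 Å MS, THF, rt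
Reagents that add atoms: tert-butyl hydroperoxide CC(C)(C)OO
Why: Catalytic asymmetric nucleophilic epoxidation of an E-enone (Weitz–Scheffer type, lanthanum BINOLate with hydroperoxide) lets the ligand antipode choose the alkene face and gives the trans 6R,7S epoxide, whereas the ring A enone is spared because its β-carbon C14 is neopentyl.

Step 20
Reactants: 35 epoxy ketone
Product: 36 (6S,7R)-chlorohydrin (C6–Cl; C7–OH)
Conditions: pyridine hydrochloride, CH2Cl2, 0 °C to rt
Reagents that add atoms: pyridine hydrochloride c1cc[nH+]cc1.[Cl-]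
Why: Acid-assisted anti opening of the epoxide by chloride occurs at the propargylic carbon C6, the C7–O bond being deactivated by the adjacent carbonyl as in β-aryl epoxy ketones, so C6 is inverted to 6S and C7 keeps its oxygen (7R).

Step 21
Reactants: 36 chlorohydrin; 37 2-bromopropanoyl bromide
Product: 38 C7 2-bromopropanoate
Conditions: pyridine, CH2Cl2, −20 °C
Reagents that add atoms: none
Why: Acylation of the only free hydroxyl with the acid bromide and pyridine at low temperature avoids re-closure of the epoxide or loss of HCl; the bromine-bearing carbon is a mixture that disappears in the next step.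

Step 22
Reactants: 38 bromopropanoate
Product: 40 β-hydroxy-γ-lactone (C6 C7 C8 C17 configured as in 45), via samarium enolate 39 (not isolated)
Conditions: SmI2 (2.2 equiv), THF, −78 °C; aq. NH4Cl
Reagents that add atoms: none
Why: In this samarium diiodide-promoted intramolecular Reformatsky reaction the C–Br bond is reduced first, and the enolate tethered through O7 can reach only the ketone face that leaves C6 and C9 trans on the new lactone (8-OH cis to C6), with the C17 methyl group turned away from the C9 chain, which sets C8 and C17.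

Step 23
Reactants: 40 silyl-protected lactone
Product: 41 tetraol (free hydroxyls at C2 C8 C9 C11)
Conditions: HF·pyridine, pyridine–THF, 0 °C to rt
Reagents that add atoms: none
Why: HF·pyridine removes all three remaining silyl ethers under mildly acidic conditions that leave the propargylic chloride, the β-hydroxy lactone and the enone intact.

Step 24
Reactants: 41 tetraol
Product: 42 C2,C9-diacetate
Conditions: Ac2O, pyridine, DMAP (cat.), CH2Cl2, 0 °C to rt
Reagents that add atoms: acetic anhydride CC(=O)OC(C)=O
Why: DMAP-catalysed acetylation esterifies the two secondary alcohols (C2 and C9) while the tertiary C8 and C11 hydroxyls stay free.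

Step 25
Reactants: 42 diacetate; 43 ethylene
Product: 45 CNP0188317.1, via butadiene 44 (not isolated)
Conditions: second-generation Grubbs catalyst (10 mol %), ethylene (1 atm), CH2Cl2, rt; then Ar purge, toluene (0.5 mM), 1,4-benzoquinone (cat.), 80 °C
Reagents that add atoms: none
Why: Ene–yne cross metathesis with ethylene turns the terminal alkyne into the 2-substituted butadiene (C16 from ethylene), and ring-closing metathesis between its vinyl end and the C2 vinyl group then forms C3=C4, the strain of an E alkene next to the exocyclic diene in the trans-fused ten-membered ring favouring the Z isomer under the reversible conditions.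

Compound list
1 | 3-methylcyclopent-2-en-1-one | CC1=CC(=O)CC1 | starting material
2 | ethynyltrimethylsilane | C#C[Si](C)(C)C | starting material
3 | diisobutyl[1-(trimethylsilyl)vinyl]aluminium | C=C([Si](C)(C)C)[Al](CC(C)C)CC(C)C | intermediate
4 | diisobutylaluminium C10=C12 enolate | C=C([Si](C)(C)C)[C@@]1(C)CCC(O[Al](CC(C)C)CC(C)C)=C1 | intermediate
5 | trimethylsilyl enol ether of (S)-3-methyl-3-[1-(trimethylsilyl)vinyl]cyclopentanone | C=C([Si](C)(C)C)[C@@]1(C)CCC(O[Si](C)(C)C)=C1 | intermediate
6 | 2-[(tert-butyldiphenylsilyl)oxy]acetaldehyde | O=CCO[Si](c1ccccc1)(c1ccccc1)C(C)(C)C | starting material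
7 | lithium C10=C12 enolate | C=C([Si](C)(C)C)[C@@]1(C)CCC([O-])=C1.[Li+] | intermediate
8 | triisopropoxytitanium C10=C12 enolate | C=C([Si](C)(C)C)[C@@]1(C)CCC(O[Ti](OC(C)C)(OC(C)C)OC(C)C)=C1 | intermediate
9 | syn-aldol ketone | C=C([Si](C)(C)C)[C@@]1(C)CCC(=O)[C@@H]1[C@H](O)CO[Si](c1ccccc1)(c1ccccc1)C(C)(C)C | intermediate
10 | C9 TIPS ether of the aldol ketone | C=C([Si](C)(C)C)[C@@]1(C)CCC(=O)[C@@H]1[C@H](O[Si](C(C)C)(C(C)C)C(C)C)CO[Si](c1ccccc1)(c1ccccc1)C(C)(C)C | intermediate
11 | ethyltriphenylphosphonium bromide | CC[P+](c1ccccc1)(c1ccccc1)c1ccccc1.[Br-] | starting material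
12 | ethylidenetriphenylphosphorane | CC=P(c1ccccc1)(c1ccccc1)c1ccccc1 | intermediate
13 | (Z)-C12-ethylidenecyclopentane | C=C([Si](C)(C)C)[C@@]1(C)CC/C(=C/C)[C@@H]1[C@H](O[Si](C(C)C)(C(C)C)C(C)C)CO[Si](c1ccccc1)(c1ccccc1)C(C)(C)C | intermediate
14 | C11,C12-diol | C=C([Si](C)(C)C)[C@@]1(C)CC[C@](O)([C@H](C)O)[C@@H]1[C@H](O[Si](C(C)C)(C(C)C)C(C)C)CO[Si](c1ccccc1)(c1ccccc1)C(C)(C)C | intermediate
15 | 1-acetylcyclopentanol (precursor of the key step) | C=C([Si](C)(C)C)[C@@]1(C)CC[C@](O)(C(C)=O)[C@@H]1[C@H](O[Si](C(C)C)(C(C)C)C(C)C)CO[Si](c1ccccc1)(c1ccccc1)C(C)(C)C | intermediate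
16 | dichloroaluminium alkoxide chelate of 15 | C=C([Si](C)(C)C)[C@@]1(C)CC[C@](O[Al](Cl)Cl)(C(C)=O)[C@@H]1[C@H](O[Si](C(C)C)(C(C)C)C(C)C)CO[Si](c1ccccc1)(c1ccccc1)C(C)(C)C | intermediate
17 | 2-hydroxy-2-methylcyclohexanone (product of the key step) | C=C([Si](C)(C)C)[C@@]1(C)CCC(=O)[C@@](C)(O)[C@@H]1[C@H](O[Si](C(C)C)(C(C)C)C(C)C)CO[Si](c1ccccc1)(c1ccccc1)C(C)(C)C | intermediate
18 | C1-vinyl ketol | C=C[C@@]1(C)CCC(=O)[C@@](C)(O)[C@@H]1[C@H](O[Si](C(C)C)(C(C)C)C(C)C)CO[Si](c1ccccc1)(c1ccccc1)C(C)(C)C | intermediate
19 | C13=C14 cyclohexenone | C=C[C@@]1(C)C=CC(=O)[C@@](C)(O)[C@@H]1[C@H](O[Si](C(C)C)(C(C)C)C(C)C)CO[Si](c1ccccc1)(c1ccccc1)C(C)(C)C | intermediate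
20 | C2 aldehyde | O=C[C@@]1(C)C=CC(=O)[C@@](C)(O)[C@@H]1[C@H](O[Si](C(C)C)(C(C)C)C(C)C)CO[Si](c1ccccc1)(c1ccccc1)C(C)(C)C | intermediate
21 | vinyl bromide | C=CBr | starting material
22 | vinylchromium dichloride | C=C[Cr](Cl)Cl | intermediate
23 | (2S)-allylic alcohol | C=C[C@H](O)[C@@]1(C)C=CC(=O)[C@@](C)(O)[C@@H]1[C@H](O[Si](C(C)C)(C(C)C)C(C)C)CO[Si](c1ccccc1)(c1ccccc1)C(C)(C)C | intermediate
24 | C2,C11-bis-TBS ether | C=C[C@H](O[Si](C)(C)C(C)(C)C)[C@@]1(C)C=CC(=O)[C@@](C)(O[Si](C)(C)C(C)(C)C)[C@@H]1[C@H](O[Si](C(C)C)(C(C)C)C(C)C)CO[Si](c1ccccc1)(c1ccccc1)C(C)(C)C | intermediate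
25 | C8 primary alcohol | C=C[C@H](O[Si](C)(C)C(C)(C)C)[C@@]1(C)C=CC(=O)[C@@](C)(O[Si](C)(C)C(C)(C)C)[C@@H]1[C@H](O[Si](C(C)C)(C(C)C)C(C)C)CO | intermediate
26 | C8 aldehyde | C=C[C@H](O[Si](C)(C)C(C)(C)C)[C@@]1(C)C=CC(=O)[C@@](C)(O[Si](C)(C)C(C)(C)C)[C@@H]1[C@H](O[Si](C(C)C)(C(C)C)C(C)C)C=O | intermediate
27 | 3-(trimethylsilyl)prop-2-ynal | O=CC#C[Si](C)(C)C | starting material
28 | iodoform | IC(I)I | starting material
29 | (iodomethanediyl)bis(dichlorochromium) | IC([Cr](Cl)Cl)[Cr](Cl)Cl | intermediate
30 | (E)-(4-iodobut-3-en-1-yn-1-yl)trimethylsilane | I/C=C/C#C[Si](C)(C)C | intermediate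
31 | (E)-4-(trimethylsilyl)but-1-en-3-ynylchromium dichloride | C[Si](C)(C)C#C/C=C/[Cr](Cl)Cl | intermediate
32 | silylated (E)-enynol | C=C[C@H](O[Si](C)(C)C(C)(C)C)[C@@]1(C)C=CC(=O)[C@@](C)(O[Si](C)(C)C(C)(C)C)[C@@H]1[C@H](O[Si](C(C)C)(C(C)C)C(C)C)[C@H](O)/C=C/C#C[Si](C)(C)C | intermediate
33 | terminal (E)-enynol | C=C[C@H](O[Si](C)(C)C(C)(C)C)[C@@]1(C)C=CC(=O)[C@@](C)(O[Si](C)(C)C(C)(C)C)[C@@H]1[C@H](O[Si](C(C)C)(C(C)C)C(C)C)[C@H](O)/C=C/C#C | intermediate
34 | (E)-enynone | C=C[C@H](O[Si](C)(C)C(C)(C)C)[C@@]1(C)C=CC(=O)[C@@](C)(O[Si](C)(C)C(C)(C)C)[C@@H]1[C@H](O[Si](C(C)C)(C(C)C)C(C)C)C(=O)/C=C/C#C | intermediate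
35 | trans-(6R,7S)-epoxy ketone | C=C[C@H](O[Si](C)(C)C(C)(C)C)[C@@]1(C)C=CC(=O)[C@@](C)(O[Si](C)(C)C(C)(C)C)[C@@H]1[C@H](O[Si](C(C)C)(C(C)C)C(C)C)C(=O)[C@H]1O[C@@H]1C#C | intermediate
36 | (6S,7R)-chlorohydrin | C=C[C@H](O[Si](C)(C)C(C)(C)C)[C@@]1(C)C=CC(=O)[C@@](C)(O[Si](C)(C)C(C)(C)C)[C@@H]1[C@H](O[Si](C(C)C)(C(C)C)C(C)C)C(=O)[C@@H](O)[C@@H](Cl)C#C | intermediate
37 | 2-bromopropanoyl bromide | CC(Br)C(=O)Br | starting material
38 | C7 2-bromopropanoate | C=C[C@H](O[Si](C)(C)C(C)(C)C)[C@@]1(C)C=CC(=O)[C@@](C)(O[Si](C)(C)C(C)(C)C)[C@@H]1[C@H](O[Si](C(C)C)(C(C)C)C(C)C)C(=O)[C@@H](OC(=O)C(C)Br)[C@@H](Cl)C#C | intermediate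
39 | samarium ester enolate | C=C[C@H](O[Si](C)(C)C(C)(C)C)[C@@]1(C)C=CC(=O)[C@@](C)(O[Si](C)(C)C(C)(C)C)[C@@H]1[C@H](O[Si](C(C)C)(C(C)C)C(C)C)C(=O)[C@@H](OC(O[Sm](I)I)=CC)[C@@H](Cl)C#C | intermediate
40 | silyl-protected β-hydroxy-γ-lactone | C=C[C@H](O[Si](C)(C)C(C)(C)C)[C@@]1(C)C=CC(=O)[C@@](C)(O[Si](C)(C)C(C)(C)C)[C@@H]1[C@H](O[Si](C(C)C)(C(C)C)C(C)C)[C@]1(O)[C@@H](C)C(=O)O[C@H]1[C@@H](Cl)C#C | intermediate
41 | tetraol | C=C[C@H](O)[C@@]1(C)C=CC(=O)[C@@](C)(O)[C@@H]1[C@H](O)[C@]1(O)[C@@H](C)C(=O)O[C@H]1[C@@H](Cl)C#C | intermediate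
42 | C2,C9-diacetate | C=C[C@H](OC(C)=O)[C@@]1(C)C=CC(=O)[C@@](C)(O)[C@@H]1[C@H](OC(C)=O)[C@]1(O)[C@@H](C)C(=O)O[C@H]1[C@@H](Cl)C#C | intermediate
43 | ethylene | C=C | starting material
44 | 2-substituted butadiene (seco-triene) | C=C[C@H](OC(C)=O)[C@@]1(C)C=CC(=O)[C@@](C)(O)[C@@H]1[C@H](OC(C)=O)[C@]1(O)[C@@H](C)C(=O)O[C@H]1[C@@H](Cl)C(=C)C=C | intermediate
45 | CNP0188317.1 (1S,2S,6S,7R,8R,9S,10S,11S,17R; 3Z) | C=C1/C=C\[C@H](OC(C)=O)[C@@]2(C)C=CC(=O)[C@@](C)(O)[C@@H]2[C@H](OC(C)=O)[C@]2(O)[C@@H](C)C(=O)O[C@H]2[C@H]1Cl | target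

Total step count: 25. Longest linear sequence: 24 steps (steps 1 to 14 and 16 to 25, from 1); step 15 is a one-step branch.

Steps most likely to fail

**Step 25 (ring closure).** Ruthenium may load slowly on the crowded C2 vinyl group. Oligomerisation may outrun closure of the strained ring. The alkene may form with E geometry.
The fallback inverts the order of ring construction. The carbocycle is closed while C8 is still a trigonal ketone carbon and the rigid trans-fused lactone is absent, and the lactone is then made transannularly.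
- The fallback sets out from 38. Ene–yne cross metathesis with ethylene gives the silyl-protected butadienyl keto ester F1.
- Ring-closing metathesis at high dilution gives the ten-membered Z-dienyl keto ester F2.
- SmI2 at −78 °C converts F2 through the macrocyclic samarium enolate F3 into the protected tricyclic hydroxy lactone F4.
- HF·pyridine gives the 2,9-dideacetyl compound F5.
- Acetylation as in step 24 comes back to the route at 45.

**Step 7 (key step).** The C13 methylene may shift in place of C10. The reaction may run through an unchelated rotamer and give the C11 epimer. The product may later equilibrate by methyl migration.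
The fallback keeps the C10–C11 disconnection but puts the acetyl group on the open ring face and runs the shift on the free alkoxide.
- The fallback sets out from 10. 1-Ethoxyvinyllithium F6 (ethyl vinyl ether, t-BuLi) adds to the ketone anti to the C9 chain to give the enol ether carbinol F7.
- Oxalic acid on wet silica hydrolyses F7 to the C12-epimeric 1-acetylcyclopentanol F8.
- KH with 18-crown-6 in THF triggers the anionic acyloin shift through the dipole-opposed anti rotamer.
- In this rotamer the acetyl methyl group points outward and C10 again meets the carbonyl face that leads to the 11S carbinol. The fallback comes back to the route at 17.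

**Step 22 (lactone annulation).** Electron transfer to the α-acyloxy ketone may cause loss of the ester. The propargylic chloride may be reduced. The five-membered closure of the enolate may be sluggish.
The fallback forms C8–C17 intermolecularly before any chloride or acyloxy group is present.
- The fallback sets out from 35. The Reformatsky reagent F9 (methyl 2-bromopropanoate, zinc, THF) adds to the C8 ketone.
- The attacked face is favoured both by a zinc chelate with the epoxide oxygen and by the Felkin–Anh model for the C9 silyloxy centre. The product is the epoxy hydroxy ester F10.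
- Pyridine hydrochloride opens the epoxide at C6 to the chlorohydrin ester F11.
- The C7 hydroxyl of F11 lactonises onto the methyl ester (PPTS if needed). The fallback comes back to the route at 40.

Further compounds
F1 | step 25 | silyl-protected butadienyl keto ester | C=C[C@H](O[Si](C)(C)C(C)(C)C)[C@@]1(C)C=CC(=O)[C@@](C)(O[Si](C)(C)C(C)(C)C)[C@@H]1[C@H](O[Si](C(C)C)(C(C)C)C(C)C)C(=O)[C@@H](OC(=O)C(C)Br)[C@@H](Cl)C(=C)C=C
F2 | step 25 | ten-membered Z-dienyl keto ester | C=C1/C=C\[C@H](O[Si](C)(C)C(C)(C)C)[C@@]2(C)C=CC(=O)[C@@](C)(O[Si](C)(C)C(C)(C)C)[C@@H]2[C@H](O[Si](C(C)C)(C(C)C)C(C)C)C(=O)[C@@H](OC(=O)C(C)Br)[C@H]1Cl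
F3 | step 25 | macrocyclic samarium enolate | C=C1/C=C\[C@H](O[Si](C)(C)C(C)(C)C)[C@@]2(C)C=CC(=O)[C@@](C)(O[Si](C)(C)C(C)(C)C)[C@@H]2[C@H](O[Si](C(C)C)(C(C)C)C(C)C)C(=O)[C@@H](OC(O[Sm](I)I)=CC)[C@H]1Cl
F4 | step 25 | protected tricyclic hydroxy lactone | C=C1/C=C\[C@H](O[Si](C)(C)C(C)(C)C)[C@@]2(C)C=CC(=O)[C@@](C)(O[Si](C)(C)C(C)(C)C)[C@@H]2[C@H](O[Si](C(C)C)(C(C)C)C(C)C)[C@]2(O)[C@@H](C)C(=O)O[C@H]2[C@H]1Cl
F5 | step 25 | 2,9-dideacetyl compound | C=C1/C=C\[C@H](O)[C@@]2(C)C=CC(=O)[C@@](C)(O)[C@@H]2[C@H](O)[C@]2(O)[C@@H](C)C(=O)O[C@H]2[C@H]1Cl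
F6 | step 7 | 1-ethoxyvinyllithium | [Li]C(=C)OCC
F7 | step 7 | enol ether carbinol | C=C([Si](C)(C)C)[C@@]1(C)CC[C@@](O)(C(=C)OCC)[C@@H]1[C@H](O[Si](C(C)C)(C(C)C)C(C)C)CO[Si](c1ccccc1)(c1ccccc1)C(C)(C)C
F8 | step 7 | C12-epimeric 1-acetylcyclopentanol | C=C([Si](C)(C)C)[C@@]1(C)CC[C@@](O)(C(C)=O)[C@@H]1[C@H](O[Si](C(C)C)(C(C)C)C(C)C)CO[Si](c1ccccc1)(c1ccccc1)C(C)(C)C
F9 | step 22 | Reformatsky reagent of methyl 2-bromopropanoate | COC(=O)C(C)[Zn]Br
F10 | step 22 | epoxy hydroxy ester | C=C[C@H](O[Si](C)(C)C(C)(C)C)[C@@]1(C)C=CC(=O)[C@@](C)(O[Si](C)(C)C(C)(C)C)[C@@H]1[C@H](O[Si](C(C)C)(C(C)C)C(C)C)[C@](O)([C@@H](C)C(=O)OC)[C@H]1O[C@@H]1C#C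
F11 | step 22 | chlorohydrin ester | C=C[C@H](O[Si](C)(C)C(C)(C)C)[C@@]1(C)C=CC(=O)[C@@](C)(O[Si](C)(C)C(C)(C)C)[C@@H]1[C@H](O[Si](C(C)C)(C(C)C)C(C)C)[C@](O)([C@@H](C)C(=O)OC)[C@@H](O)[C@@H](Cl)C#C
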